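**Plan**

- Retrosynthesis cuts, in this order: the C9 silyl ether, C5=C16, C6–Cl, the lactone C7–O bond and C8–C17; then the C4–O–C8 bridge with C5–C8, which go back to a furan; then C8–C9 (ten-membered ring), C2–C3, C11=C12 (ring A), C13–C14 and C1–C10.
- Forward: an Ireland–Claisen rearrangement joins C1–C10, an allylation adds C12/C13, ring-closing metathesis closes ring A, an aldol appends a bromofuran through C2–C3, a Nozaki–Hiyama–Kishi reaction closes the ten-membered ring at C8–C9, an Achmatowicz rearrangement turns the furan into the 4,8-ether-bridged pyranone, and the C17 unit, lactone, chlorine and C16 follow.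
- Enabling feature: ring A (C1, C14, C13, C12, C11, C10) holds its only alkene between C11 and C12. C11 carries only the C20 methyl and C12 only hydrogen, so a 2-butenyl-type olefin on C10 and an allyl group on the C14 carbinol are metathesis partners, and the olefin carbon lost from C11 can carry a stereocentre.
- Stereochemistry: one carbinol centre from a CBS reduction steers the chair Ireland–Claisen (quaternary C1 and C10 in one event) and is then cut out as propene by the metathesis. C14 and C2 come from Ipc2B reagents, C4 from transfer hydrogenation, C9 from Felkin–Anh addition, C8 from the bridge, and C17, C7 and C6 from exo-face attack on the bicycle.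

Key step: step 8

Remark: atoms are labelled with briarane numbering (C1–C10 ten-membered ring; C11–C14 complete ring A; C15 methyl on C1; C16 methylene on C5; C17 lactone α-carbon; C20 methyl on C11); R/S descriptors are those of each compound and can change with substituents.
Assumption: the Ipc2B reagents derived from (+)-α-pinene are taken to add allyl to the Si face of the aldehyde and, as the enol borinate of a methyl ketone, to the Re face; if either sense is found reversed, the antipodal reagent is used.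
Assumption: compounds 1, 2, 5, 18 and 30 and all named reagents are taken as commercially available.

**Route**

Step 1
Reactants: 1 2-[(4-methoxybenzyl)oxy]acetaldehyde; 2 3-(triphenyl-λ5-phosphanylidene)butan-2-one
Product: 3 (3E)-5-[(4-methoxybenzyl)oxy]-3-methylpent-3-en-2-one
Conditions: toluene, 80 °C
Reagents that add atoms: none
Why: Wittig olefination with a stabilised α-branched ylide should give the (E)-trisubstituted enone.

Step 2
Reactants: 3 (3E)-5-[(4-methoxybenzyl)oxy]-3-methylpent-3-en-2-one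
Product: 4 (2R,3E)-5-[(4-methoxybenzyl)oxy]-3-methylpent-3-en-2-ol
Conditions: (S)-Me-CBS oxazaborolidine (10 mol %), BH3·SMe2, THF, −20 °C; MeOH
Reagents that add atoms: none
Why: Corey–Bakshi–Shibata reduction; the (S)-catalyst should deliver hydride with the alkenyl group as the large substituent and set the (R)-carbinol.

Step 3
Reactants: 4 (2R,3E)-5-[(4-methoxybenzyl)oxy]-3-methylpent-3-en-2-ol; 5 3-ethoxy-2-methyl-3-oxopropanoic acid (ethyl hydrogen methylmalonate, racemic)
Product: 6 1-ethyl 3-[(2R,3E)-5-[(4-methoxybenzyl)oxy]-3-methylpent-3-en-2-yl] 2-methylpropanedioate (both epimers at the malonate CH)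
Conditions: DCC, DMAP (cat.), CH2Cl2, 0 → 23 °C
Reagents that add atoms: none
Why: Steglich esterification of a secondary allylic alcohol; the epimeric malonate carbon is planarised in step 4.

Step 4
Reactants: 6 mixed malonate
Product: 9 (2R,3S,4E)-2-(ethoxycarbonyl)-3-{[(4-methoxybenzyl)oxy]methyl}-2,4-dimethylhex-4-enoic acid, via silyl ketene acetal 7 (not isolated), via trimethylsilyl ester 8 (not isolated)
Conditions: LiN(SiMe3)2, Me3SiCl, THF, −78 → 45 °C; then 1 M HCl
Reagents that add atoms: none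
Why: Ireland–Claisen rearrangement; the chelated (Z)-silyl ketene acetal (ester cis to OSiMe3) should react through a chair with the carbinol methyl and the (E)-olefin substituent equatorial, which carries the (R)-carbinol configuration to quaternary C1 (R) and to C10 (S) in one event and leaves an (E)-trisubstituted olefin.

Step 5
Reactants: 9 half acid
Product: 10 ethyl (2R,3S,4E)-2-(hydroxymethyl)-3-{[(4-methoxybenzyl)oxy]methyl}-2,4-dimethylhex-4-enoate
Conditions: BH3·SMe2, THF, 0 °C; MeOH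
Reagents that add atoms: none
Why: chemoselective borane reduction; the free acid (as acyloxyborane) should be reduced faster than the ester or the hindered trisubstituted olefin.

Step 6
Reactants: 10 hydroxy ester
Product: 11 ethyl (2R,3S,4E)-2-formyl-3-{[(4-methoxybenzyl)oxy]methyl}-2,4-dimethylhex-4-enoate
Conditions: Dess–Martin periodinane, NaHCO3, CH2Cl2, 0 → 23 °C
Reagents that add atoms: none
Why: Dess–Martin oxidation of a neopentylic primary alcohol to a non-enolisable aldehyde.

Step 7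
Reactants: 11 formyl ester
Product: 13 ethyl (2R,3S,4E)-2-[(1S)-1-hydroxybut-3-en-1-yl]-3-{[(4-methoxybenzyl)oxy]methyl}-2,4-dimethylhex-4-enoate, via borinic ester 12 (not isolated)
Conditions: (−)-Ipc2B(allyl), Et2O, −78 °C; then NaOH, H2O2, 0 °C
Reagents that add atoms: (−)-B-allyldiisopinocampheylborane, C=CCB([C@@H]1C[C@@H]2C[C@H]([C@H]1C)C2(C)C)[C@@H]1C[C@@H]2C[C@H]([C@H]1C)C2(C)C
Why: Brown allylboration; the reagent should add allyl to the Si face of the aldehyde through a chair transition state under reagent control and set C14 as S.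

Step 8
Reactants: 13 hydroxy diene
Product: 14 ethyl (1R,2S,6S)-6-hydroxy-2-{[(4-methoxybenzyl)oxy]methyl}-1,3-dimethylcyclohex-3-ene-1-carboxylate (ring A)
Conditions: second-generation Grubbs catalyst RuCl2(H2IMes)(PCy3)(=CHPh) (5 mol %), CH2Cl2 (5 mM), 40 °C, argon purge
Reagents that add atoms: none
Why: Ring-closing olefin metathesis: the ruthenium benzylidene should initiate at the terminal vinyl group (C12), the new alkylidene adds across the trisubstituted C11=CH(CH3) olefin through a ruthenacyclobutane, and cycloreversion forms C11=C12 while the ethylidene fragment leaves as propene. The closest known reaction type is ring-closing metathesis of a 1,7-diene with one trisubstituted partner to a 1-methylcyclohexene, here on an Ireland–Claisen product. Ring A is closed as a six-membered carbocycle by joining the two olefinic carbons C11 and C12 of the 1,7-diene; no other ring is formed. No stereocentre is created, C1, C10 and C14 are not touched, and the propene that is lost carries away the carbinol carbon whose configuration was relayed to C1 and C10 in step 4. The step needs cyclisation to beat cross-metathesis at the single terminal olefin and olefin migration; the quaternary C1 between the two chains (gem-disubstituent effect), the six-membered ring size and high dilution with removal of propene should secure this.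

Step 9
Reactants: 14 ring A hydroxy ester
Product: 15 (1S,5S,6S)-6-(hydroxymethyl)-5-{[(4-methoxybenzyl)oxy]methyl}-4,6-dimethylcyclohex-3-en-1-ol
Conditions: LiAlH4, THF, 0 → 23 °C
Reagents that add atoms: none
Why: LiAlH4 reduction of the hindered ester to the primary alcohol; no stereocentre is affected.

Step 10
Reactants: 15 diol
Product: 16 (1R,2S,6S)-6-hydroxy-2-{[(4-methoxybenzyl)oxy]methyl}-1,3-dimethylcyclohex-3-ene-1-carbaldehyde
Conditions: TEMPO (cat.), PhI(OAc)2, CH2Cl2, 23 °C
Reagents that add atoms: none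
Why: nitroxyl-catalysed oxidation is selective for the primary over the secondary alcohol and stops at the aldehyde.

Step 11
Reactants: 16 hydroxy aldehyde
Product: 17 (1S,5S,6R)-6-formyl-5-{[(4-methoxybenzyl)oxy]methyl}-4,6-dimethylcyclohex-3-en-1-yl acetate
Conditions: Ac2O, pyridine, DMAP (cat.), CH2Cl2, 0 °C
Reagents that add atoms: acetic anhydride, CC(=O)OC(C)=O
Why: acylation installs the C14 acetate of the target and removes the free hydroxyl before the boron aldol.

Step 12
Reactants: 17 acetoxy aldehyde; 18 1-(5-bromofuran-2-yl)ethan-1-one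
Product: 21 (1S,5S,6S)-6-[(1R)-3-(5-bromofuran-2-yl)-1-hydroxy-3-oxopropyl]-5-{[(4-methoxybenzyl)oxy]methyl}-4,6-dimethylcyclohex-3-en-1-yl acetate, via enol borinate 19 (not isolated), via boron aldolate 20 (not isolated)
Conditions: 18, (−)-Ipc2BCl, Et3N, Et2O, 0 °C; then 17, −78 → −20 °C; H2O2, pH 7 buffer, MeOH
Reagents that add atoms: none
Why: boron-mediated aldol reaction of a methyl ketone; the diisopinocampheyl enol borinate should add to the Re face of the non-enolisable aldehyde under reagent control and set C2 as R.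

Step 13
Reactants: 21 aldol adduct
Product: 22 (1S,5S,6R)-6-[(1R)-1-acetoxy-3-(5-bromofuran-2-yl)-3-oxopropyl]-5-{[(4-methoxybenzyl)oxy]methyl}-4,6-dimethylcyclohex-3-en-1-yl acetate
Conditions: Ac2O, pyridine, DMAP (cat.), CH2Cl2, 0 °C
Reagents that add atoms: acetic anhydride, CC(=O)OC(C)=O
Why: acylation installs the C2 acetate of the target at 0 °C, where β-elimination of the β-acetoxy ketone should stay slow.

Step 14
Reactants: 22 diacetate
Product: 23 (1S,5S,6R)-6-[(1R)-1-acetoxy-3-(5-bromofuran-2-yl)-3-oxopropyl]-5-(hydroxymethyl)-4,6-dimethylcyclohex-3-en-1-yl acetate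
Conditions: DDQ, CH2Cl2/pH 7 buffer, 0 °C
Reagents that add atoms: none
Why: oxidative cleavage of the 4-methoxybenzyl ether; the acylated bromofuran, the acetates and the ring A olefin should be inert.

Step 15
Reactants: 23 primary alcohol
Product: 24 (1S,5S,6R)-6-[(1R)-1-acetoxy-3-(5-bromofuran-2-yl)-3-oxopropyl]-5-formyl-4,6-dimethylcyclohex-3-en-1-yl acetate
Conditions: Dess–Martin periodinane, NaHCO3, CH2Cl2, 0 °C; used at once
Reagents that add atoms: none
Why: buffered Dess–Martin oxidation gives the β,γ-unsaturated aldehyde without base, so that C10 should not epimerise or move into conjugation.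

Step 16
Reactants: 24 bromofuryl aldehyde
Product: 25 ten-membered furanophane alcohol (C5–C8 = furan-2,5-diyl; C4 ketone; 9-hydroxyl; 2,14-diacetate; 1R,2R,9R,10S,14S)
Conditions: CrCl2 (6 equiv), NiCl2 (cat.), DMSO/THF, 23 °C, slow addition (1 mM)
Reagents that add atoms: none
Why: Nozaki–Hiyama–Kishi reaction; nickel-catalysed insertion into the furyl C–Br bond, transmetalation to trivalent chromium and intramolecular addition to the aldehyde should close the ten-membered ring, with Felkin–Anh attack anti to quaternary C1 setting C9 as R and with ketone and acetates untouched.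

Step 17
Reactants: 25 furanophane alcohol
Product: 26 9-O-tert-butyldimethylsilyl furanophane ketone (1R,2R,9R,10S,14S)
Conditions: tBuMe2SiOTf, 2,6-lutidine, CH2Cl2, −78 → 0 °C
Reagents that add atoms: tert-butyldimethylsilyl trifluoromethanesulfonate, CC(C)(C)[Si](C)(C)OS(=O)(=O)C(F)(F)F
Why: silylation blocks the C9 hydroxyl so that only the C4 hydroxyl can take part in step 19.

Step 18
Reactants: 26 furyl ketone
Product: 27 furanophane C4 alcohol (1R,2R,4S,9R,10S,14S)
Conditions: RuCl(p-cymene)[(S,S)-TsDPEN] (2 mol %), HCO2H/Et3N (5:2), CH2Cl2, 23 °C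
Reagents that add atoms: none
Why: Noyori asymmetric transfer hydrogenation of a 2-acylfuran; the (S,S)-catalyst should give the (S)-furyl carbinol at C4 under catalyst control.

Step 19
Reactants: 27 furfuryl alcohol
Product: 29 bridged pyranone hemiketal (4,8-epoxy bridge; C5 ketone; C6=C7; 8-hydroxyl; 1R,2R,4S,8S,9R,10S,14S), via cis-enedione 28 (not isolated)
Conditions: NBS, NaHCO3, THF/H2O (4:1), 0 °C
Reagents that add atoms: water, O
Why: Achmatowicz rearrangement; oxidative opening of the furan and transannular attack of the C4 hydroxyl on the C8 ketone should give the pyranone, with C8 fixed because C3 and C9 must be cis on the new ring.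

Step 20
Reactants: 30 propanoic acid
Product: 31 1,1-bis(trimethylsilyloxy)prop-1-ene
Conditions: LiN(iPr)2 (2.1 equiv), THF, 0 °C; Me3SiCl, −78 → 23 °C
Reagents that add atoms: chlorotrimethylsilane, C[Si](C)(C)Cl
Why: double deprotonation and O-silylation, the standard preparation of ketene bis(silyl) acetals.

Step 21
Reactants: 29 bridged hemiketal; 31 1,1-bis(trimethylsilyloxy)prop-1-ene
Product: 33 C8 C-glycoside acid ((2R)-propanoic acid unit on C8; 1R,2R,4S,8R,9R,10S,14S,17R), via trimethylsilyl ester 32 (not isolated)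
Conditions: 31 (3 equiv), Me3SiOTf (0.2 equiv), CH2Cl2, −78 → −40 °C; aq. NaH2PO4
Reagents that add atoms: none
Why: Mukaiyama-type C-glycosylation of a hemiketal; the bridgehead oxocarbenium ion can be attacked only from the exo face, which fixes C8, and an open transition state with the C17 methyl anti to the bulky C9 substituent should set C17 as R.

Step 22
Reactants: 33 enone acid
Product: 34 keto lactone (C5 ketone, C6 methylene; 1R,2R,4S,7S,8S,9R,10S,14S,17R)
Conditions: DBU (0.2 equiv), MeCN, 23 °C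
Reagents that add atoms: none
Why: intramolecular oxa-Michael addition of the carboxylate to the enone (5-exo-trig) gives the γ-lactone, which can only be cis-fused and so sets C7.

Step 23
Reactants: 34 keto lactone
Product: 36 6-chloro ketone (1R,2R,4S,6R,7R,8S,9R,10S,14S,17R), via silyl enol ether 35 (not isolated)
Conditions: Me3SiOTf, Et3N, CH2Cl2, 0 °C; then N-chlorosuccinimide, THF, −78 → 0 °C
Reagents that add atoms: N-chlorosuccinimide, O=C1CCC(=O)N1Cl
Why: soft enolisation away from the bridgehead C4, then electrophilic chlorination of the silyl enol ether from the exo face opposite the five-carbon bridge, should place chlorine at C6 cis to the lactone oxygen.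

Step 24
Reactants: 36 6-chloro ketone
Product: 37 9-O-tert-butyldimethylsilyl ether of the target (1R,2R,4S,6S,7R,8S,9R,10S,14S,17R)
Conditions: Tebbe reagent Cp2Ti(μ-CH2)(μ-Cl)AlMe2 (1.2 equiv), pyridine (cat.), THF/toluene, −40 → 0 °C
Reagents that add atoms: Tebbe reagent, C[Al-]1(C)C[Ti](C2C=CC=C2)(C2C=CC=C2)[Cl+]1
Why: Tebbe methylenation; the non-basic titanium methylidene should convert the ketone to the exocyclic olefin faster than it reacts with esters and without β-elimination.

Step 25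
Reactants: 37 silyl ether
Product: 38 CNP0198838.2 (1R,2R,4S,6S,7R,8R,9R,10S,14S,17R)
Conditions: HF·pyridine, pyridine, THF, 0 → 23 °C
Reagents that add atoms: none
Why: fluoride-mediated cleavage of the silyl ether should free the C9 hydroxyl without touching acetates, lactone or the allylic chloride.

**Compound list**

1 | 2-[(4-methoxybenzyl)oxy]acetaldehyde | COc1ccc(COCC=O)cc1 | starting material
2 | 3-(triphenyl-λ5-phosphanylidene)butan-2-one | CC(=O)C(C)=P(c1ccccc1)(c1ccccc1)c1ccccc1 | starting material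
3 | (3E)-5-[(4-methoxybenzyl)oxy]-3-methylpent-3-en-2-one | COc1ccc(COC/C=C(\C)C(C)=O)cc1 | intermediate
4 | (2R,3E)-5-[(4-methoxybenzyl)oxy]-3-methylpent-3-en-2-ol | COc1ccc(COC/C=C(\C)[C@@H](C)O)cc1 | intermediate
5 | 3-ethoxy-2-methyl-3-oxopropanoic acid (racemic) | CCOC(=O)C(C)C(=O)O | starting material
6 | 1-ethyl 3-[(2R,3E)-5-[(4-methoxybenzyl)oxy]-3-methylpent-3-en-2-yl] 2-methylpropanedioate (both malonate epimers) | CCOC(=O)C(C)C(=O)O[C@H](C)/C(C)=C/COCc1ccc(OC)cc1 | intermediate
7 | (Z)-trimethylsilyl ketene acetal of 6 (ethoxycarbonyl cis to OSiMe3) | CCOC(=O)/C(C)=C(\O[Si](C)(C)C)O[C@H](C)/C(C)=C/COCc1ccc(OC)cc1 | intermediate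
8 | trimethylsilyl ester of 9 | CCOC(=O)[C@@](C)(C(=O)O[Si](C)(C)C)[C@@H](COCc1ccc(OC)cc1)/C(C)=C/C | intermediate
9 | (2R,3S,4E)-2-(ethoxycarbonyl)-3-{[(4-methoxybenzyl)oxy]methyl}-2,4-dimethylhex-4-enoic acid | CCOC(=O)[C@@](C)(C(=O)O)[C@@H](COCc1ccc(OC)cc1)/C(C)=C/C | intermediate
10 | ethyl (2R,3S,4E)-2-(hydroxymethyl)-3-{[(4-methoxybenzyl)oxy]methyl}-2,4-dimethylhex-4-enoate | CCOC(=O)[C@@](C)(CO)[C@@H](COCc1ccc(OC)cc1)/C(C)=C/C | intermediate
11 | ethyl (2R,3S,4E)-2-formyl-3-{[(4-methoxybenzyl)oxy]methyl}-2,4-dimethylhex-4-enoate | CCOC(=O)[C@@](C)(C=O)[C@@H](COCc1ccc(OC)cc1)/C(C)=C/C | intermediate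
12 | diisopinocampheylborinic ester of 13 | CCOC(=O)[C@@](C)([C@@H](OB([C@@H]1C[C@@H]2C[C@H]([C@H]1C)C2(C)C)[C@@H]1C[C@@H]2C[C@H]([C@H]1C)C2(C)C)CC=C)[C@@H](COCc1ccc(OC)cc1)/C(C)=C/C | intermediate
13 | ethyl (2R,3S,4E)-2-[(1S)-1-hydroxybut-3-en-1-yl]-3-{[(4-methoxybenzyl)oxy]methyl}-2,4-dimethylhex-4-enoate | CCOC(=O)[C@@](C)([C@@H](O)CC=C)[C@@H](COCc1ccc(OC)cc1)/C(C)=C/C | intermediate
14 | ethyl (1R,2S,6S)-6-hydroxy-2-{[(4-methoxybenzyl)oxy]methyl}-1,3-dimethylcyclohex-3-ene-1-carboxylate | CCOC(=O)[C@@]1(C)[C@@H](O)CC=C(C)[C@@H]1COCc1ccc(OC)cc1 | intermediate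
15 | (1S,5S,6S)-6-(hydroxymethyl)-5-{[(4-methoxybenzyl)oxy]methyl}-4,6-dimethylcyclohex-3-en-1-ol | OC[C@@]1(C)[C@@H](O)CC=C(C)[C@@H]1COCc1ccc(OC)cc1 | intermediate
16 | (1R,2S,6S)-6-hydroxy-2-{[(4-methoxybenzyl)oxy]methyl}-1,3-dimethylcyclohex-3-ene-1-carbaldehyde | O=C[C@@]1(C)[C@@H](O)CC=C(C)[C@@H]1COCc1ccc(OC)cc1 | intermediate
17 | (1S,5S,6R)-6-formyl-5-{[(4-methoxybenzyl)oxy]methyl}-4,6-dimethylcyclohex-3-en-1-yl acetate | O=C[C@@]1(C)[C@@H](OC(C)=O)CC=C(C)[C@@H]1COCc1ccc(OC)cc1 | intermediate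
18 | 1-(5-bromofuran-2-yl)ethan-1-one | CC(=O)c1ccc(Br)o1 | starting material
19 | diisopinocampheyl enol borinate of 18 | C=C(OB([C@@H]1C[C@@H]2C[C@H]([C@H]1C)C2(C)C)[C@@H]1C[C@@H]2C[C@H]([C@H]1C)C2(C)C)c1ccc(Br)o1 | intermediate
20 | diisopinocampheylboron aldolate of 21 | O=C(C[C@@H](OB([C@@H]1C[C@@H]2C[C@H]([C@H]1C)C2(C)C)[C@@H]1C[C@@H]2C[C@H]([C@H]1C)C2(C)C)[C@@]1(C)[C@@H](OC(C)=O)CC=C(C)[C@@H]1COCc1ccc(OC)cc1)c1ccc(Br)o1 | intermediate
21 | (1S,5S,6S)-6-[(1R)-3-(5-bromofuran-2-yl)-1-hydroxy-3-oxopropyl]-5-{[(4-methoxybenzyl)oxy]methyl}-4,6-dimethylcyclohex-3-en-1-yl acetate | O=C(C[C@@H](O)[C@@]1(C)[C@@H](OC(C)=O)CC=C(C)[C@@H]1COCc1ccc(OC)cc1)c1ccc(Br)o1 | intermediate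
22 | (1S,5S,6R)-6-[(1R)-1-acetoxy-3-(5-bromofuran-2-yl)-3-oxopropyl]-5-{[(4-methoxybenzyl)oxy]methyl}-4,6-dimethylcyclohex-3-en-1-yl acetate | O=C(C[C@@H](OC(C)=O)[C@@]1(C)[C@@H](OC(C)=O)CC=C(C)[C@@H]1COCc1ccc(OC)cc1)c1ccc(Br)o1 | intermediate
23 | (1S,5S,6R)-6-[(1R)-1-acetoxy-3-(5-bromofuran-2-yl)-3-oxopropyl]-5-(hydroxymethyl)-4,6-dimethylcyclohex-3-en-1-yl acetate | O=C(C[C@@H](OC(C)=O)[C@@]1(C)[C@@H](OC(C)=O)CC=C(C)[C@@H]1CO)c1ccc(Br)o1 | intermediate
24 | (1S,5S,6R)-6-[(1R)-1-acetoxy-3-(5-bromofuran-2-yl)-3-oxopropyl]-5-formyl-4,6-dimethylcyclohex-3-en-1-yl acetate | O=C(C[C@@H](OC(C)=O)[C@@]1(C)[C@@H](OC(C)=O)CC=C(C)[C@@H]1C=O)c1ccc(Br)o1 | intermediate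
25 | ten-membered furanophane alcohol (C5–C8 furan-2,5-diyl, C4 ketone; 1R,2R,9R,10S,14S) | O=C1C[C@@H](OC(C)=O)[C@@]2(C)[C@@H](OC(C)=O)CC=C(C)[C@@H]2[C@@H](O)c2ccc1o2 | intermediate
26 | 9-O-tert-butyldimethylsilyl furanophane ketone (1R,2R,9R,10S,14S) | O=C1C[C@@H](OC(C)=O)[C@@]2(C)[C@@H](OC(C)=O)CC=C(C)[C@@H]2[C@@H](O[Si](C)(C)C(C)(C)C)c2ccc1o2 | intermediate
27 | furanophane C4 alcohol (1R,2R,4S,9R,10S,14S) | O[C@H]1C[C@@H](OC(C)=O)[C@@]2(C)[C@@H](OC(C)=O)CC=C(C)[C@@H]2[C@@H](O[Si](C)(C)C(C)(C)C)c2ccc1o2 | intermediate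
28 | (6Z)-4-hydroxy-5,8-dione (ring-opened furan; 1R,2R,4S,9R,10S,14S) | O[C@H]1C[C@@H](OC(C)=O)[C@@]2(C)[C@@H](OC(C)=O)CC=C(C)[C@@H]2[C@@H](O[Si](C)(C)C(C)(C)C)C(=O)/C=C\C1=O | intermediate
29 | bridged pyranone hemiketal (4,8-epoxy, C5 ketone, C6=C7, 8-OH; 1R,2R,4S,8S,9R,10S,14S) | O=C1[C@@H]2C[C@@H](OC(C)=O)[C@@]3(C)[C@@H](OC(C)=O)CC=C(C)[C@@H]3[C@@H](O[Si](C)(C)C(C)(C)C)[C@@](O)(O2)C=C1 | intermediate
30 | propanoic acid | CCC(=O)O | starting material
31 | 1,1-bis(trimethylsilyloxy)prop-1-ene | CC=C(O[Si](C)(C)C)O[Si](C)(C)C | intermediate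
32 | trimethylsilyl ester of 33 | O=C1[C@@H]2C[C@@H](OC(C)=O)[C@@]3(C)[C@@H](OC(C)=O)CC=C(C)[C@@H]3[C@@H](O[Si](C)(C)C(C)(C)C)[C@](O2)([C@@H](C)C(=O)O[Si](C)(C)C)C=C1 | intermediate
33 | C8 C-glycoside acid (1R,2R,4S,8R,9R,10S,14S,17R) | O=C1[C@@H]2C[C@@H](OC(C)=O)[C@@]3(C)[C@@H](OC(C)=O)CC=C(C)[C@@H]3[C@@H](O[Si](C)(C)C(C)(C)C)[C@](O2)([C@@H](C)C(=O)O)C=C1 | intermediate
34 | keto lactone (C5 ketone, C6 methylene; 1R,2R,4S,7S,8S,9R,10S,14S,17R) | O=C1[C@@H]2C[C@@H](OC(C)=O)[C@@]3(C)[C@@H](OC(C)=O)CC=C(C)[C@@H]3[C@@H](O[Si](C)(C)C(C)(C)C)[C@]3(O2)[C@@H](C)C(=O)O[C@H]3C1 | intermediate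
35 | C5 trimethylsilyl enol ether of 34 (C5=C6) | C[Si](C)(C)OC=1[C@@H]2C[C@@H](OC(C)=O)[C@@]3(C)[C@@H](OC(C)=O)CC=C(C)[C@@H]3[C@@H](O[Si](C)(C)C(C)(C)C)[C@]3(O2)[C@@H](C)C(=O)O[C@H]3C=1 | intermediate
36 | 6-chloro ketone (1R,2R,4S,6R,7R,8S,9R,10S,14S,17R) | O=C1[C@@H]2C[C@@H](OC(C)=O)[C@@]3(C)[C@@H](OC(C)=O)CC=C(C)[C@@H]3[C@@H](O[Si](C)(C)C(C)(C)C)[C@]3(O2)[C@@H](C)C(=O)O[C@H]3[C@H]1Cl | intermediate
37 | 9-O-tert-butyldimethylsilyl ether of the target (1R,2R,4S,6S,7R,8S,9R,10S,14S,17R) | C=C1[C@@H]2C[C@@H](OC(C)=O)[C@@]3(C)[C@@H](OC(C)=O)CC=C(C)[C@@H]3[C@@H](O[Si](C)(C)C(C)(C)C)[C@]3(O2)[C@@H](C)C(=O)O[C@H]3[C@H]1Cl | intermediate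
38 | CNP0198838.2: 2,14-diacetoxy-6-chloro-4,8-epoxy-9-hydroxybriara-5(16),11-diene 7-lactone (1R,2R,4S,6S,7R,8R,9R,10S,14S,17R) | C=C1[C@@H]2C[C@@H](OC(C)=O)[C@@]3(C)[C@@H](OC(C)=O)CC=C(C)[C@@H]3[C@@H](O)[C@]3(O2)[C@@H](C)C(=O)O[C@H]3[C@H]1Cl | target

**Step count and risks**

Total step count: 25. Longest linear sequence: 24 steps (steps 1–19 and 21–25; step 20 is a one-step side branch).

The three steps most likely to fail:

Step 21. The silyl ketene acetal may add in a conjugate sense to C7 of the enone instead of substituting at C8, or ionisation at the bridgehead may be too slow. The fallback masks the enone and sets out from 29. Thiophenol and Et3N should add to C7 from the exo face to give the 7-phenylthio ketone hemiketal F1. Me3SiOTf and 31 should then give the 7-phenylthio C-glycoside acid F2, since acetal activation outruns aldol addition to a saturated ketone. NaIO4 should oxidise the sulfide to the sulfoxide F3. Thermal syn-elimination of F3 (toluene, 80 °C) restores the C6=C7 enone, and the route is rejoined at 33.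

Step 24. The Lewis-acidic titanium reagent may trigger β-elimination of the lactone carboxylate or of chloride, or may also methylenate the ester carbonyls. The fallback is a two-stage Peterson olefination and sets out from 36. Me3SiCH2MgCl/CeCl3 (THF, −78 °C) should add to the ketone from the exo face without enolisation to give the β-hydroxysilane F4. Aqueous HF in MeCN should then effect the acid-mediated elimination and cleave the silyl ether in the same operation, so the route is rejoined at the target 38.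

Step 8. Turnover at the trisubstituted olefin may be slow, so that catalyst decomposition, olefin migration or dimerisation through the terminal vinyl group competes with ring closure. The fallback forms the same C11=C12 bond by carbonyl coupling and sets out from 13. OsO4 (cat.), NaIO4 and 2,6-lutidine (dioxane/H2O) should cleave both olefins to the keto aldehyde F5. Intramolecular McMurry coupling (TiCl3(DME)1.5, Zn–Cu couple, DME, reflux, slow addition) should then join the C11 ketone and the C12 aldehyde, and the route is rejoined at 14.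

**Further compounds**

F1 | step 21 | 7-phenylthio ketone hemiketal (thiophenol adduct of 29) | O=C1[C@@H]2C[C@@H](OC(C)=O)[C@@]3(C)[C@@H](OC(C)=O)CC=C(C)[C@@H]3[C@@H](O[Si](C)(C)C(C)(C)C)[C@@](O)(O2)[C@@H](Sc4ccccc4)C1
F2 | step 21 | 7-phenylthio C-glycoside acid | O=C1[C@@H]2C[C@@H](OC(C)=O)[C@@]3(C)[C@@H](OC(C)=O)CC=C(C)[C@@H]3[C@@H](O[Si](C)(C)C(C)(C)C)[C@](O2)([C@@H](C)C(=O)O)[C@@H](Sc4ccccc4)C1
F3 | step 21 | sulfoxide of F2 (both sulfur epimers) | O=C1[C@@H]2C[C@@H](OC(C)=O)[C@@]3(C)[C@@H](OC(C)=O)CC=C(C)[C@@H]3[C@@H](O[Si](C)(C)C(C)(C)C)[C@](O2)([C@@H](C)C(=O)O)[C@@H](S(=O)c4ccccc4)C1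
F4 | step 24 | β-hydroxysilane (5-hydroxy-5-(trimethylsilylmethyl) adduct of 36) | C[Si](C)(C)C[C@@]1(O)[C@@H]2C[C@@H](OC(C)=O)[C@@]3(C)[C@@H](OC(C)=O)CC=C(C)[C@@H]3[C@@H](O[Si](C)(C)C(C)(C)C)[C@]3(O2)[C@@H](C)C(=O)O[C@H]3[C@H]1Cl
F5 | step 8 | keto aldehyde: ethyl (2R,3S)-2-[(1S)-1-hydroxy-3-oxopropyl]-3-{[(4-methoxybenzyl)oxy]methyl}-2-methyl-4-oxopentanoate | CCOC(=O)[C@@](C)([C@@H](O)CC=O)[C@@H](COCc1ccc(OC)cc1)C(C)=O
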